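**Strategy.** The route rests on cutting out the cyclopentanone inside the bicyclo[3.2.1]octenedione: the bridging C=O, the quaternary carbon, the CH bearing 4-hydroxyphenyl, the CH bearing 3,5-dihydroxyphenyl and the bridgehead CH. This ring is a spiro ring on a second cyclopentanone. The key step builds it in one operation. A carbene-generated homoenolate of 3,5-dimethoxycinnamaldehyde adds through its benzylic carbon to the arylidene carbon of a 2-(4-methoxybenzylidene)cyclopentanone. The enolate carbon is then acylated by the acyl azolium, joining the ketone carbon to the quaternary centre. The precursor is a chiral-pool three-component coupling product whose aryl-bearing carbon steers the annulation and is epimerised afterwards.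

Key step: step 4

Remark: ring B is the cyclopentanone ring that comes from 1, ring C the cyclopentanone made in step 4. The carbinol centres of 4, 5 and 15 and the acetyl-bearing carbon of 19 are left undefined because the following step removes or equilibrates them. Compounds 1, 2, 3, 7, 8, 14 and 18 are taken as commercial.

**Step 1**
Reactants: 1 (4S)-4-[(tert-butyldimethylsilyl)oxy]cyclopent-2-en-1-one, 2 4-methoxyphenylmagnesium bromide, 3 4-methoxybenzaldehyde
Product: 4 (2R,3R,4S)-4-[(tert-butyldimethylsilyl)oxy]-2-[hydroxy(4-methoxyphenyl)methyl]-3-(4-methoxyphenyl)cyclopentan-1-one (both carbinol epimers)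
Conditions: 2 (1.3 equiv), CuBr·SMe2 (10 mol%), THF, −78 °C; then 3 (1.5 equiv), −78 °C; aq. NH4Cl
Reagents that add atoms: none
Why: Copper-catalysed 1,4-addition of the aryl Grignard should occur anti to the silyloxy group, and the magnesium enolate is trapped at C2 by the aldehyde anti to the new aryl group (three-component conjugate addition–aldol coupling).

**Step 2**
Reactants: 4 the aldol adduct
Product: 6 (2E,3S,4S)-4-[(tert-butyldimethylsilyl)oxy]-2-(4-methoxybenzylidene)-3-(4-methoxyphenyl)cyclopentan-1-one, via mesylate 5 (not isolated)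
Conditions: MsCl (1.5 equiv), DMAP (4 equiv), CH2Cl2, 0 °C to rt
Reagents that add atoms: none
Why: Mesylation and DMAP-mediated E1cB elimination should give the conjugated (E)-arylidene ketone (aryl anti to C=O), the mild base leaving the β-silyloxy group in place.

**Step 3**
Reactants: 7 3,5-dimethoxybenzaldehyde, 8 (triphenylphosphoranylidene)acetaldehyde
Product: 9 (E)-3-(3,5-dimethoxyphenyl)prop-2-enal
Conditions: PhMe, 80 °C
Reagents that add atoms: none
Why: Wittig olefination with the stabilised formyl ylide should give the (E)-enal.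

**Step 4**
Reactants: 6 the (E)-arylidene ketone, 9 the enal (1.5 equiv)
Product: 11 8-[(tert-butyldimethylsilyl)oxy]-3-(3,5-dimethoxyphenyl)-4,9-bis(4-methoxyphenyl)spiro[4.4]nonane-1,6-dione (C3 and C4 aryl groups trans; C4 aryl on the side of C9; C9 aryl on the side of C4 and trans to the C8 silyloxy group), via acyl azolium enolate 10 (not isolated)
Conditions: 1,3-bis(2,4,6-trimethylphenyl)imidazolium chloride (15 mol%), DBU (15 mol%), THF, rt, 9 added over 6 h
Reagents that add atoms: none
Why: The carbene adds to enal 9 to give the Breslow intermediate, whose homoenolate β-carbon adds to the benzylidene carbon of 6 (bond CH(3,5-dimethoxyphenyl)–CH(4-methoxyphenyl)); tautomerisation gives acyl azolium enolate 10, whose enolate α-carbon attacks the acyl azolium carbon (bond ring C=O–quaternary carbon) and releases the carbene. The closest known reaction type is the carbene-catalysed homoenolate annulation of cinnamaldehydes with 2-arylidene cyclopentanones, which gives spirocyclopentanones. The one ring closed is the cyclopentanone (ring C), by a 5-exo-trig C-acylation of the enolate. The benzylidene carbon and the quaternary carbon should be set by approach of the three-carbon unit to the face of the (E)-alkene anti to the C3 aryl group of ring B, which puts the new C=O trans and the new CH(aryl) arm cis to that aryl group, while the (E)-geometry keeps the 4-methoxyphenyl group on the side of C3; the CH(3,5-dimethoxyphenyl) centre follows from the open, antiperiplanar Michael transition state that leads to the trans-diaryl ring. The step needs C-acylation to win over aldol addition to the ring ketone with β-lactone formation, and over self-condensation of the enal: the aldol path would build a β-lactone on a strained bicyclo[3.3.0] frame, and slow addition keeps the enal concentration low.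

**Step 5**
Reactants: 11 the silyloxy spirodiketone
Product: 13 3-(3,5-dimethoxyphenyl)-4,9-bis(4-methoxyphenyl)spiro[4.4]non-7-ene-1,6-dione with the C9 aryl group cis to C1=O and trans to C4, via kinetic enone 12 (not isolated)
Conditions: DBU (3 equiv), PhMe, 80 °C
Reagents that add atoms: none
Why: DBU should effect E1cB loss of the β-silyloxy group to enone 12 and then equilibrate the now γ-acidic benzylic centre through the dienolate, so that the 4-methoxyphenyl group moves from the face of the bulky CH(aryl) arm of the spiro centre to the face of its C=O arm (thermodynamic control).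

**Step 6**
Reactants: 13 the spiro enone, 14 3,5-dimethoxyphenylmagnesium chloride, 3 4-methoxybenzaldehyde
Product: 15 7-[hydroxy(4-methoxyphenyl)methyl]-3,8-bis(3,5-dimethoxyphenyl)-4,9-bis(4-methoxyphenyl)spiro[4.4]nonane-1,6-dione (C8 aryl trans to C9 aryl; C7 side chain trans to C8 aryl; both carbinol epimers)
Conditions: 14 (2.2 equiv), CuI (1.1 equiv), THF, −40 °C; 13, −78 °C; then 3 (2 equiv), −78 °C; aq. NH4Cl
Reagents that add atoms: none
Why: The diarylcuprate should add to the enone β-carbon anti to the neighbouring 4-methoxyphenyl group without touching the hindered ketone of ring C, and the enolate is trapped by the aldehyde (second three-component conjugate addition–aldol coupling).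

**Step 7**
Reactants: 15 the aldol adduct
Product: 17 4′-(3,5-dimethoxyphenyl)-5,7-dimethoxy-3,5′,8-tris(4-methoxyphenyl)-3,3a,8,8a-tetrahydro-1H-spiro[cyclopenta[a]indene-2,1′-cyclopentane]-1,2′-dione (cis ring fusion; C3 and C8 aryl groups both on the face of the ring-fusion hydrogens), via arylidene ketone 16 (not isolated)
Conditions: TfOH (2 equiv), CH2Cl2, −40 to 0 °C
Reagents that add atoms: none
Why: Ionisation of the 4-methoxybenzylic alcohol (in equilibrium with arylidene ketone 16) gives a cation that is trapped by the adjacent 3,5-dimethoxyphenyl ring at its activated ortho carbon (intramolecular Friedel–Crafts alkylation); only the cis-fused bicyclo[3.3.0] ring can form, which resets the α-centre through the enol, and the aryl group takes the exo position trans to the carbonyl arm.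

**Step 8**
Reactants: 17 the indane-fused spirodiketone, 18 1-acetyl-1H-benzotriazole
Product: 19 the 3′-acetyl derivative of 17 (β-diketone; acetyl-bearing carbon labile)
Conditions: 18 (1.5 equiv), MgBr2·OEt2 (2.5 equiv), i-Pr2NEt (3 equiv), CH2Cl2, rt
Reagents that add atoms: none
Why: Soft enolisation and C-acylation with the acylbenzotriazole should give the β-diketone at the only CH2 next to a ketone, since acylation at the tertiary α-CH of the other ketone would give a non-enolisable product and is not driven.

**Step 9**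
Reactants: 19 the triketone
Product: 21 the hepta-O-methyl ether of the target, via aldol 20 (not isolated)
Conditions: TsOH·H2O (0.2 equiv), PhMe, reflux, Dean–Stark
Reagents that add atoms: none
Why: Acid-catalysed intramolecular aldol condensation of the acetyl methyl group onto the 1,5-related ring B carbonyl should close the six-membered ring (Robinson-type closure); the acetyl group can reach that carbonyl only from the face of ring C that carries it, which fixes the bridgehead CH, and dehydration can only give the enone conjugated with the new ketone.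

**Step 10**
Reactants: 21 the hepta-O-methyl ether
Product: 22 CNP0407321.1
Conditions: BBr3 (14 equiv), CH2Cl2, −78 °C to rt; then H2O
Reagents that add atoms: none
Why: BBr3 should cleave the seven aryl methyl ethers without touching the enedione or any stereocentre.

**Compound list**

1 | (4S)-4-[(tert-butyldimethylsilyl)oxy]cyclopent-2-en-1-one | O=C1C=C[C@@H](O[Si](C)(C)C(C)(C)C)C1 | starting material
2 | 4-methoxyphenylmagnesium bromide | COc1ccc([Mg]Br)cc1 | starting material
3 | 4-methoxybenzaldehyde | COc1ccc(C=O)cc1 | starting material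
4 | (2R,3R,4S)-4-[(tert-butyldimethylsilyl)oxy]-2-[hydroxy(4-methoxyphenyl)methyl]-3-(4-methoxyphenyl)cyclopentan-1-one, both carbinol epimers | O=C1C[C@H](O[Si](C)(C)C(C)(C)C)[C@@H](c2ccc(OC)cc2)[C@@H]1C(O)c1ccc(OC)cc1 | intermediate
5 | methanesulfonate of 4 | O=C1C[C@H](O[Si](C)(C)C(C)(C)C)[C@@H](c2ccc(OC)cc2)[C@@H]1C(OS(C)(=O)=O)c1ccc(OC)cc1 | intermediate (not isolated)
6 | (2E,3S,4S)-4-[(tert-butyldimethylsilyl)oxy]-2-(4-methoxybenzylidene)-3-(4-methoxyphenyl)cyclopentan-1-one | O=C1C[C@H](O[Si](C)(C)C(C)(C)C)[C@@H](c2ccc(OC)cc2)/C1=C\c1ccc(OC)cc1 | intermediate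
7 | 3,5-dimethoxybenzaldehyde | COc1cc(C=O)cc(OC)c1 | starting material
8 | (triphenylphosphoranylidene)acetaldehyde | O=CC=P(c1ccccc1)(c1ccccc1)c1ccccc1 | starting material
9 | (E)-3-(3,5-dimethoxyphenyl)prop-2-enal | O=C/C=C/c1cc(OC)cc(OC)c1 | intermediate
10 | acyl azolium enolate: Michael adduct of the homoenolate of 9 on 6, bound to 1,3-dimesitylimidazol-2-ylidene | [O-]C1=C([C@H](c2ccc(OC)cc2)[C@H](CC(=O)c2n(-c3c(C)cc(C)cc3C)cc[n+]2-c2c(C)cc(C)cc2C)c2cc(OC)cc(OC)c2)[C@H](c2ccc(OC)cc2)[C@@H](O[Si](C)(C)C(C)(C)C)C1 | intermediate (not isolated)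
11 | 8-[(tert-butyldimethylsilyl)oxy]-3-(3,5-dimethoxyphenyl)-4,9-bis(4-methoxyphenyl)spiro[4.4]nonane-1,6-dione; C3/C4 aryls trans, C4 aryl on the side of C9, C9 aryl on the side of C4 and trans to the silyloxy group | O=C1C[C@H](O[Si](C)(C)C(C)(C)C)[C@@H](c2ccc(OC)cc2)[C@]12C(=O)C[C@H](c1cc(OC)cc(OC)c1)[C@H]2c1ccc(OC)cc1 | intermediate
12 | 3-(3,5-dimethoxyphenyl)-4,9-bis(4-methoxyphenyl)spiro[4.4]non-7-ene-1,6-dione, C9 aryl cis to C4 | O=C1C=C[C@@H](c2ccc(OC)cc2)[C@]12C(=O)C[C@H](c1cc(OC)cc(OC)c1)[C@H]2c1ccc(OC)cc1 | intermediate (not isolated)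
13 | 3-(3,5-dimethoxyphenyl)-4,9-bis(4-methoxyphenyl)spiro[4.4]non-7-ene-1,6-dione, C9 aryl cis to C1=O and trans to C4 | O=C1C=C[C@H](c2ccc(OC)cc2)[C@]12C(=O)C[C@H](c1cc(OC)cc(OC)c1)[C@H]2c1ccc(OC)cc1 | intermediate
14 | 3,5-dimethoxyphenylmagnesium chloride | COc1cc(OC)cc([Mg]Cl)c1 | starting material
15 | 7-[hydroxy(4-methoxyphenyl)methyl]-3,8-bis(3,5-dimethoxyphenyl)-4,9-bis(4-methoxyphenyl)spiro[4.4]nonane-1,6-dione; C8 aryl trans to C9 aryl, C7 side chain trans to C8 aryl, both carbinol epimers | O=C1[C@H](C(O)c2ccc(OC)cc2)[C@@H](c2cc(OC)cc(OC)c2)[C@H](c2ccc(OC)cc2)[C@]12C(=O)C[C@H](c1cc(OC)cc(OC)c1)[C@H]2c1ccc(OC)cc1 | intermediate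
16 | (7E)-7-(4-methoxybenzylidene)-3,8-bis(3,5-dimethoxyphenyl)-4,9-bis(4-methoxyphenyl)spiro[4.4]nonane-1,6-dione | O=C1/C(=C/c2ccc(OC)cc2)[C@@H](c2cc(OC)cc(OC)c2)[C@H](c2ccc(OC)cc2)[C@]12C(=O)C[C@H](c1cc(OC)cc(OC)c1)[C@H]2c1ccc(OC)cc1 | intermediate (not isolated)
17 | 4′-(3,5-dimethoxyphenyl)-5,7-dimethoxy-3,5′,8-tris(4-methoxyphenyl)-3,3a,8,8a-tetrahydro-1H-spiro[cyclopenta[a]indene-2,1′-cyclopentane]-1,2′-dione; cis-fused, C3 and C8 aryls on the face of the ring-fusion hydrogens | O=C1[C@H]2[C@H](c3ccc(OC)cc3)c3c(OC)cc(OC)cc3[C@H]2[C@H](c2ccc(OC)cc2)[C@]12C(=O)C[C@H](c1cc(OC)cc(OC)c1)[C@H]2c1ccc(OC)cc1 | intermediate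
18 | 1-acetyl-1H-benzotriazole | CC(=O)n1nnc2ccccc21 | starting material
19 | 3′-acetyl derivative of 17 (β-diketone, acetyl-bearing carbon labile) | O=C1[C@H]2[C@H](c3ccc(OC)cc3)c3c(OC)cc(OC)cc3[C@H]2[C@H](c2ccc(OC)cc2)[C@]12C(=O)C(C(C)=O)[C@H](c1cc(OC)cc(OC)c1)[C@H]2c1ccc(OC)cc1 | intermediate
20 | bridged aldol: tertiary alcohol from addition of the acetyl CH3 of 19 to the ring B carbonyl | O=C1C[C@]2(O)[C@H]3[C@H](c4ccc(OC)cc4)c4c(OC)cc(OC)cc4[C@H]3[C@H](c3ccc(OC)cc3)[C@]23C(=O)[C@H]1[C@H](c1cc(OC)cc(OC)c1)[C@H]3c1ccc(OC)cc1 | intermediate (not isolated)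
21 | hepta-O-methyl ether of the target | O=C1C=C2[C@H]3[C@H](c4ccc(OC)cc4)c4c(OC)cc(OC)cc4[C@H]3[C@H](c3ccc(OC)cc3)[C@]23C(=O)[C@H]1[C@H](c1cc(OC)cc(OC)c1)[C@H]3c1ccc(OC)cc1 | intermediate
22 | CNP0407321.1 | O=C1C=C2[C@H]3[C@H](c4ccc(O)cc4)c4c(O)cc(O)cc4[C@H]3[C@H](c3ccc(O)cc3)[C@]23C(=O)[C@H]1[C@H](c1cc(O)cc(O)c1)[C@H]3c1ccc(O)cc1 | target

**Step count.** Total: 10 steps. Longest linear sequence: 9 steps (1, 2, 4, 5, 6, 7, 8, 9, 10, from compound 1).

**Steps most likely to fail**

Step 4. The acyl azolium enolate may close through aldol addition to the ring B ketone followed by β-lactone formation and loss of CO2 instead of C-acylation. The C-acylation may also take place from the other rotamer about the new CH(aryl)–ring bond, on the face syn to the C3 aryl group. DBU may eliminate the silyloxy group before the annulation. The fallback sets out from 6 and 9 and separates the two bond formations. The same carbene-catalysed homoenolate addition is run in THF/MeOH so that methanol intercepts the acyl azolium, which should give the open-chain Michael adduct methyl 4-[3-(tert-butyldimethylsilyloxy)-2-(4-methoxyphenyl)-5-oxocyclopentyl]-3-(3,5-dimethoxyphenyl)-4-(4-methoxyphenyl)butanoate F1. Treatment with LiN(SiMe3)2 (2.5 equiv, THF, −78 to 0 °C) should then cause E1cB loss of the silanolate and an anionic Dieckmann-type C-acylation of the cross-conjugated dienolate by the ester. The fallback comes back to the route at 12, which is equilibrated to 13 under the conditions of step 5.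

Step 5. Reprotonation of the dienolate at the α-carbon may move the double bond out of conjugation with the ketone and towards the aryl group, or the equilibration may stop before the cis epimer is used up. The fallback sets out from 11 and makes the benzylic centre α to a carbonyl, so that no alkene isomer can form.
- Desilylation with Bu4NF/AcOH (THF, 0 °C) should give the β-hydroxy ketone F2.
- Oxidation with Dess–Martin periodinane, then Et3N, should give the spiro cyclopentane-1,3-dione F3 with the 4-methoxyphenyl group equilibrated to the face of the C=O arm of the spiro centre.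
- Tf2O and 2,6-lutidine should sulfonylate the oxygen of the less hindered carbonyl, remote from the spiro centre, to give the vinyl triflate F4.
- Reduction with Pd(OAc)2, PPh3 and Et3SiH (DMF, 60 °C) replaces the triflate by hydrogen, and the fallback comes back at 13.

Step 9. Enolisation of the β-diketone away from its methyl group, and acid-promoted loss of the acetyl group, may outrun attack on the hindered ring B carbonyl. The fallback sets out from 19 and makes the methyl carbon the nucleophile by silylation. TMSCl/Et3N, then LiN(i-Pr)2 and TMSCl (THF, −78 °C), should give the 1,3-bis(trimethylsilyloxy)diene F5, the tertiary α-CH of the other ketone being kinetically slow to deprotonate. TiCl4 (CH2Cl2, −78 °C) should then trigger an intramolecular Mukaiyama aldol addition through the terminal carbon. Acidic work-up with TsOH dehydrates the aldol, and the fallback comes back at 21.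

**Further compounds**

F1 | step 4 | methyl 4-[3-(tert-butyldimethylsilyloxy)-2-(4-methoxyphenyl)-5-oxocyclopentyl]-3-(3,5-dimethoxyphenyl)-4-(4-methoxyphenyl)butanoate | O=C1C[C@H](O[Si](C)(C)C(C)(C)C)[C@@H](c2ccc(OC)cc2)[C@@H]1[C@H](c1ccc(OC)cc1)[C@H](CC(=O)OC)c1cc(OC)cc(OC)c1
F2 | step 5 | 8-hydroxy-3-(3,5-dimethoxyphenyl)-4,9-bis(4-methoxyphenyl)spiro[4.4]nonane-1,6-dione | O=C1C[C@H](O)[C@@H](c2ccc(OC)cc2)[C@]12C(=O)C[C@H](c1cc(OC)cc(OC)c1)[C@H]2c1ccc(OC)cc1
F3 | step 5 | 3-(3,5-dimethoxyphenyl)-4,9-bis(4-methoxyphenyl)spiro[4.4]nonane-1,6,8-trione, C9 aryl cis to C1=O | O=C1CC(=O)[C@H](c2ccc(OC)cc2)[C@]12C(=O)C[C@H](c1cc(OC)cc(OC)c1)[C@H]2c1ccc(OC)cc1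
F4 | step 5 | 8-(trifluoromethanesulfonyloxy)-3-(3,5-dimethoxyphenyl)-4,9-bis(4-methoxyphenyl)spiro[4.4]non-7-ene-1,6-dione | O=C1C=C(OS(=O)(=O)C(F)(F)F)[C@H](c2ccc(OC)cc2)[C@]12C(=O)C[C@H](c1cc(OC)cc(OC)c1)[C@H]2c1ccc(OC)cc1
F5 | step 9 | 1,3-bis(trimethylsilyloxy)diene of 19 | O=C1[C@H]2[C@H](c3ccc(OC)cc3)c3c(OC)cc(OC)cc3[C@H]2[C@H](c2ccc(OC)cc2)[C@]12C(O[Si](C)(C)C)=C(C(=C)O[Si](C)(C)C)[C@H](c1cc(OC)cc(OC)c1)[C@H]2c1ccc(OC)cc1
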